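I choose to judge these flasks by one number: how much rival reagent a target molecule meets during the run.

    substrate + coupling partner → target (k1 = 0.042 M⁻¹ s⁻¹)
    substrate + rival reagent → side product (k2 = 0.013 M⁻¹ s⁻¹)
    rival reagent + target → over-reaction product (k3 = 0.13 M⁻¹ s⁻¹)
    2 rival reagent → self-condensation product (k4 = 0.083 M⁻¹ s⁻¹)

in all of them: substrate 0.092 M; coupling partner 0.166 M; time 2.0 min

|  | rival reagent |
|---|---|
| epsilon | 0.0600 M |
| delta | 0.100 M |
| eta | 0.150 M |
| gamma | 0.250 M |

- where a step has two of a species, its rate is k times that concentration squared, and two are used at each turn
- "hardly changes" means that all values lie within two and a half points (for a concentration: within two and a half percent of the largest)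
- run time (epsilon): 2.0 min

- share of target in all that became target or side product or over-reaction product for epsilon, delta, eta, gamma, in this order
- the shape of the row from first to last (rises, then falls / falls all the way / hardly changes / rises all the way / falls, then rises)

In epsilon at the start, self-condensation removes rival reagent at 0.00996 s⁻¹ per unit of it, faster than substrate does at 0.00120 s⁻¹. So I let self-condensation carry the curve. The inverse of c(rival reagent) then climbs straight at 0.166 M⁻¹ s⁻¹. The mean of the curve is the logarithm of its start-to-end ratio over that slope and the time, 0.0395 M for epsilon.

Target is lost pseudo-first-order in rival reagent. I define the exposure as the over-reaction constant times mean c(rival reagent) times the run time, the number of target lifetimes in the run: 0.616 for epsilon. For delta, eta and gamma it is 0.858, 1.08 and 1.40. Target grows from nothing, so I take its mean as its final value over 2. Over-reaction product over target is then the exposure over 2.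

One number is not quite enough, since substrate also leaks to side product. The same mean gives the selectivity factor, 13.6 for epsilon and 5.97 for gamma, with coupling partner held at its charge. Both factors together give 71.2%, 63.5%, 57.4% and 50.4%. My share shrinks as the exposure grows, and the exposure climbs from each flask to the next, so my row: falls all the way.

The forecast gives 71.6%, 62.6%, 57.4% and 50.3%, so its shape is falls all the way: “More rival reagent steadily lowers the share”. At delta it lies lower than mine.

The flasks give 71.5%, 63.5%, 57.4% and 50.5%, so the row falls all the way. From epsilon to gamma, target at 2.00 min goes from 38.0% to 28.7% of the substrate charged, while substrate left goes from 46.9% to 43.3%. The exposure over 2 is 0.308 for epsilon, where over-reaction product over target stands at 0.293. For gamma it is 0.700, where that ratio stands at 0.640.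

(The constants used here were set for the occasion; the rest is arithmetic.)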